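**Plan**

- Numbering (target skeleton): ring carbons C1–C10 (C1 carries the methylidene, C5 = CMe2, C6/C10 = ring fusion, C9 = quaternary), C11 = side-chain CH, C12–C15 = lactone (β-CH, α-CH–OAc, C=O, OCH2), C16 = CH2OAc.
- Cuts: C1=CH2 and both acetates; C13–O, C12–C15 and C12=C13 of the lactone; the C8 carbonyl; then C11–C16 and C9–C10 together (formaldehyde + alkenylcyclobutanol); C8–C9 (alkenyllithium + cyclobutanone); the cyclobutane bonds C6–C7/C8–C10 (allene + enone); C1–C2 (one-carbon ring enlargement).
- What makes the key step possible: C9 (quaternary, in the five-membered ring) is bonded directly to C11 (the methine carrying C16H2OAc). Both centres can therefore come from one anti addition to a C9=C11 double bond, with C16 as the incoming electrophile and ring-fusion carbon C10 shifting over from the cyclobutanol carbon C8.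
- Forward order of rings: cyclobutane (photocycloaddition), seven-membered ring (six-to-seven homologation), cyclopentanone (four-to-five expansion, key step), six-membered unsaturated lactone through O16, five-membered lactone by acyl shift to O15.
- Stereochemistry: cis fusion (C6, C10) from the photocycloaddition; absolute configuration from a lipase resolution at C1; C8 by convex-face addition; C9/C11 from the key step (retention at C10, anti addition, (E) alkene); C12 by addition trans to the C11 substituent in the six-membered lactone; C13 by hydroxylation anti to the C12 substituent.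

Key step: step 11

Remark: compounds 3–6 are racemic (the SMILES show the enantiomer carried on); from 7 onward every compound is a single enantiomer.
Assumption: the lipase acylates the (2R)-alcohol of 6, as the usual size-based preference for secondary alcohols predicts, so the wanted series is collected as acetate 7.

**Route**

Step 1
Reactants: 1 4,4-dimethylcyclohex-2-en-1-one; 2 propa-1,2-diene (allene)
Product: 3 (±)-cis-5,5-dimethyl-8-methylidenebicyclo[4.2.0]octan-2-one
Conditions: allene (excess), THF, hν (Hg lamp, Pyrex), −78 °C; then basic Al2O3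
Reagents that add atoms: none
Why: Enone–allene [2+2] photocycloaddition should join the central allene carbon to the enone α-carbon (head-to-head), which puts the future C8 carbonyl next to C10 as the key step demands (a ketene acetal would give the 1,4-oxygenated isomer), and alumina epimerises any trans-fused adduct at the α-carbon to the cis ring fusion.

Step 2
Reactants: 3 (±)-cis-5,5-dimethyl-8-methylidenebicyclo[4.2.0]octan-2-one
Product: 5 (±)-cis-6,6-dimethyl-9-methylidenebicyclo[5.2.0]nonan-2-one, via α-silyl ketone 4 (not isolated)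
Conditions: Me3SiCHN2, BF3·OEt2, CH2Cl2, −78 to −30 °C; then 1 M HCl, THF
Reagents that add atoms: trimethylsilyldiazomethane, C[Si](C)(C)C=[N+]=[N-]
Why: Lewis-acid-promoted diazoalkane ring homologation (Tiffeneau–Demjanov type) should insert the new carbon on the CH2 side, because the less substituted α-carbon migrates in preference to the cyclobutyl methine, and dilute acid then removes the C-silyl group without disturbing the cis fusion.

Step 3
Reactants: 5 (±)-cis-6,6-dimethyl-9-methylidenebicyclo[5.2.0]nonan-2-one
Product: 6 (±)-(1R*,2R*,7R*)-6,6-dimethyl-9-methylidenebicyclo[5.2.0]nonan-2-ol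
Conditions: LiBH(s-Bu)3, THF, −78 °C; aq. NH4Cl
Reagents that add atoms: none
Why: Hydride reduction with a bulky trialkylborohydride should attack the C1 carbonyl from the face of H-10, away from the cyclobutane, giving the alcohol cis to the four-membered ring (either C1 epimer would serve, since C1 returns to a ketone).

Step 4
Reactants: 6 (±)-(1R*,2R*,7R*)-6,6-dimethyl-9-methylidenebicyclo[5.2.0]nonan-2-ol
Product: 7 (1R,2R,7R)-6,6-dimethyl-9-methylidenebicyclo[5.2.0]nonan-2-yl acetate
Conditions: vinyl acetate, immobilised Candida antarctica lipase B, t-BuOMe, 30 °C, run to about half conversion; chromatographic removal of the unreacted alcohol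
Reagents that add atoms: vinyl acetate, C=COC(C)=O
Why: Lipase-catalysed kinetic resolution (enantioselective transesterification) should acylate the (2R)-carbinol, which belongs to the ring-fusion series of the target, and leave its mirror image as free alcohol.

Step 5
Reactants: 7 (1R,2R,7R)-6,6-dimethyl-9-methylidenebicyclo[5.2.0]nonan-2-yl acetate
Product: 8 (1R,2R,7R)-6,6-dimethyl-9-methylidenebicyclo[5.2.0]nonan-2-ol
Conditions: K2CO3, MeOH, rt
Reagents that add atoms: none
Why: Base-catalysed transesterification (methanolysis) frees the alcohol without touching any stereocentre.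

Step 6
Reactants: 8 (1R,2R,7R)-6,6-dimethyl-9-methylidenebicyclo[5.2.0]nonan-2-ol
Product: 9 tert-butyldimethylsilyl ether of 8
Conditions: t-BuMe2SiOTf, 2,6-lutidine, CH2Cl2, 0 °C
Reagents that add atoms: tert-butyldimethylsilyl trifluoromethanesulfonate, CC(C)(C)[Si](C)(C)OS(=O)(=O)C(F)(F)F
Why: Silylation with the reactive silyl triflate should protect the hindered C1 alcohol, which must be masked so that the cyclobutanone of the next step is not a free β-hydroxy ketone open to retro-aldol cleavage.

Step 7
Reactants: 9 tert-butyldimethylsilyl ether of 8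
Product: 11 (1S,2R,7R)-2-(tert-butyldimethylsilyloxy)-6,6-dimethylbicyclo[5.2.0]nonan-9-one, via secondary ozonide 10 (not isolated)
Conditions: O3, CH2Cl2, −78 °C; then Me2S, −78 °C to rt
Reagents that add atoms: ozone, [O-][O+]=O
Why: Ozonolysis of the 1,1-disubstituted alkene with neutral reductive work-up should give the cyclobutanone (C8) without epimerising the adjacent ring-fusion carbon.

Step 8
Reactants: 12 but-2-yn-1-ol
Product: 13 triethyl(but-2-yn-1-yloxy)silane
Conditions: Et3SiCl, imidazole, CH2Cl2, 0 °C
Reagents that add atoms: chlorotriethylsilane, CC[Si](Cl)(CC)CC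
Why: Silylation gives a C12 ether that is inert to the organometallic steps and can later be oxidised directly to the aldehyde while tert-butyldimethylsilyl ethers stay in place.

Step 9
Reactants: 13 triethyl(but-2-yn-1-yloxy)silane
Product: 15 triethyl[(E)-3-iodobut-2-en-1-yloxy]silane, via alkenylzirconocene chloride 14 (not isolated)
Conditions: Cp2Zr(H)Cl (2 equiv), THF, 50 °C; then iodine, THF, 0 °C
Reagents that add atoms: iodine, [I][I]
Why: Hydrozirconation–iodination adds Zr–H syn, excess reagent equilibrates the metal to the less hindered methyl-bearing carbon, and iodinolysis with retention should give the (E)-iodide (iodine trans to the CH2O group).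

Step 10
Reactants: 15 triethyl[(E)-3-iodobut-2-en-1-yloxy]silane; 11 (1S,2R,7R)-2-(tert-butyldimethylsilyloxy)-6,6-dimethylbicyclo[5.2.0]nonan-9-one
Product: 17 (1S,2R,7R,9S)-2-(tert-butyldimethylsilyloxy)-6,6-dimethyl-9-[(E)-4-(triethylsilyloxy)but-2-en-2-yl]bicyclo[5.2.0]nonan-9-ol, via alkenyllithium 16 (not isolated)
Conditions: t-BuLi (2 equiv), Et2O, −78 °C; then 11, −78 °C; aq. NH4Cl
Reagents that add atoms: none
Why: Iodine–lithium exchange with retention of alkene geometry followed by 1,2-addition to the strained, highly electrophilic cyclobutanone should occur from the convex face (opposite the seven-membered ring and the C1 silyloxy group), placing the C8 oxygen on the concave face.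

Step 11
Reactants: 17 (1S,2R,7R,9S)-2-(tert-butyldimethylsilyloxy)-6,6-dimethyl-9-[(E)-4-(triethylsilyloxy)but-2-en-2-yl]bicyclo[5.2.0]nonan-9-ol; 18 formaldehyde (used as paraformaldehyde)
Product: 20 (1S,3aR,8R,8aR)-8-(tert-butyldimethylsilyloxy)-1-[(2R)-1-hydroxy-3-(triethylsilyloxy)propan-2-yl]-1,4,4-trimethyloctahydroazulen-2(1H)-one, via aluminium alkoxide 19 (not isolated)
Conditions: (CH2O)n, Me2AlCl (3 equiv), CH2Cl2, −78 to −20 °C; aq. potassium sodium tartrate
Reagents that add atoms: none
Why: Me2AlCl converts the tertiary hydroxyl into its aluminium alkoxide (methane is lost and stray protons are scavenged) and activates monomeric formaldehyde, which attacks the less substituted alkene carbon C11 (bond C11–C16) while the antiperiplanar cyclobutane bond C8–C10 shifts to the tertiary cationic centre developing at C9 (bond C9–C10) and the alkoxide oxygen becomes the C8 carbonyl. The closest known chemistry is the electrophile-triggered semipinacol (Prins–pinacol) ring expansion of 1-alkenylcyclobutanols together with Me2AlCl-mediated formaldehyde additions to trisubstituted alkenes. The cyclopentanone is not closed by a cyclisation but by a 1,2-alkyl shift that enlarges the four-membered ring by one carbon, driven by release of cyclobutane strain. C10 migrates with retention, and since C16 and C10 add to opposite faces of the alkene the (E) geometry fixes C11 relative to C9. C9 is set by the rotamer about C8–C9: the conformer with the C9 methyl beside the small carbinol oxygen and the vinylic C11–H beside C7H2 should react, because the alternative forces the branching C11 into the concave face next to C1, and this conformer leaves the methyl cis to C1 as in the target. The step needs C10 to migrate in preference to C7 (the more substituted ring-fusion carbon has the higher migratory aptitude), attack at C11 and not C9 (tertiary cation), and ring expansion faster than proton loss or chloride capture (alkoxide push plus strain release).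

Step 12
Reactants: 20 key-step hydroxy ketone
Product: 21 16-O-tert-butyldimethylsilyl ether of 20
Conditions: t-BuMe2SiCl, imidazole, DMF, rt
Reagents that add atoms: tert-butyldimethylsilyl chloride, CC(C)(C)[Si](C)(C)Cl
Why: Silylation of the primary C16 hydroxyl keeps the two CH2O arms on C11 distinct (C16 tert-butyldimethylsilyl, C12 triethylsilyl) and removes the only acidic proton before enolate chemistry.

Step 13
Reactants: 21 16-O-tert-butyldimethylsilyl ether of 20
Product: 23 C7=C8 enol trifluoromethanesulfonate of 21, via potassium enolate 22 (not isolated)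
Conditions: KN(SiMe3)2, THF, −78 °C; then PhN(SO2CF3)2, −78 to 0 °C
Reagents that add atoms: N-phenylbis(trifluoromethanesulfonimide), O=S(=O)(N(c1ccccc1)S(=O)(=O)C(F)(F)F)C(F)(F)F
Why: Enolate O-sulfonylation can give only one enol triflate because the C8 ketone has α-hydrogens at C7 alone (C9 is quaternary).

Step 14
Reactants: 23 C7=C8 enol trifluoromethanesulfonate of 21
Product: 24 8-deoxo compound (C7 and C8 are CH2; 1-O- and 16-O-tert-butyldimethylsilyl and 12-O-triethylsilyl ethers; stereocentres as in 20)
Conditions: H2 (3 atm), PtO2, NaHCO3, EtOAc, rt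
Reagents that add atoms: none
Why: Hydrogenolysis of the vinyl C–O bond and hydrogenation of the resulting C7=C8 alkene over PtO2 complete a two-step ketone-to-methylene deoxygenation that creates no stereocentre, with bicarbonate buffering the acid released so the silyl ethers survive.

Step 15
Reactants: 24 8-deoxo bis(tert-butyldimethylsilyl) triethylsilyl ether
Product: 25 C12 aldehyde (1-O- and 16-O-tert-butyldimethylsilyl ethers; C11 as in 20)
Conditions: (COCl)2, Me2SO, CH2Cl2, −78 to −40 °C; then Et3N, −78 °C to 0 °C
Reagents that add atoms: none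
Why: Swern oxidation converts a primary triethylsilyl ether directly into the aldehyde (the chlorosulfonium salt cleaves the Si–O bond) while tert-butyldimethylsilyl ethers are left, and the cold amine quench protects the C11 stereocentre α to the new carbonyl.

Step 16
Reactants: 25 C12 aldehyde
Product: 26 methyl (Z)-enoate (C12=C13 with C14 as CO2Me; 16-O- and 1-O-tert-butyldimethylsilyl ethers)
Conditions: (CF3CH2O)2P(O)CH2CO2Me, KN(SiMe3)2, 18-crown-6, THF, −78 °C
Reagents that add atoms: methyl bis(2,2,2-trifluoroethyl)phosphonoacetate, COC(=O)CP(=O)(OCC(F)(F)F)OCC(F)(F)F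
Why: Still–Gennari olefination should give the (Z)-enoate needed for ring closure onto O16, and at −78 °C the α-branched aldehyde should not epimerise.

Step 17
Reactants: 26 methyl (Z)-enoate
Product: 28 5,6-dihydro-2H-pyran-2-one (lactone O16–C14 with C12=C13; C11 is ring position 5 and carries the hydroazulenyl group; 1-O-tert-butyldimethylsilyl ether), via hydroxy enoate 27 (not isolated)
Conditions: camphorsulfonic acid (cat.), MeOH–CH2Cl2, 0 °C to rt
Reagents that add atoms: none
Why: Acid-catalysed methanolysis removes the primary silyl ether much faster than the hindered secondary one at C1, and the freed C16 hydroxyl lactonises onto the cis ester (desilylation–lactonisation).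

Step 18
Reactants: 28 5,6-dihydro-2H-pyran-2-one
Product: 30 γ-lactone alcohol (lactone O15–C14; C12 bears the C11 side chain with free 16-OH; 1-O-tert-butyldimethylsilyl ether), via hydroxymethyl δ-lactone 29 (not isolated)
Conditions: MeOH, Ph2CO (0.3 equiv), hν (350 nm), rt; evaporate; camphorsulfonic acid (cat.), CH2Cl2, rt
Reagents that add atoms: methanol, CO
Why: Photosensitised radical conjugate addition puts a hydroxymethyl radical on the β-carbon C12 trans to the large substituent on the neighbouring ring carbon C11 (this trans-4,5 relation is the C12 configuration of the target), and acid-catalysed acyl migration to the more stable five-membered lactone then frees the C16 hydroxyl.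

Step 19
Reactants: 30 γ-lactone alcohol
Product: 31 16-O-triethylsilyl ether of 30
Conditions: Et3SiCl, imidazole, CH2Cl2, 0 °C
Reagents that add atoms: chlorotriethylsilane, CC[Si](Cl)(CC)CC
Why: Silylation blocks O16, which as an alkoxide under the next step's base would attack the lactone and shift the acyl group back to the six-membered ring.

Step 20
Reactants: 31 16-O-triethylsilyl ether of 30
Product: 34 13,16-diol (13S; trans α-hydroxy γ-lactone; 1-O-tert-butyldimethylsilyl ether), via potassium enolate 32 (not isolated), via α-hydroxy lactone silyl ether 33 (not isolated)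
Conditions: KN(SiMe3)2, THF, −78 °C; 2-(phenylsulfonyl)-3-phenyloxaziridine, −78 °C; then AcOH–H2O–THF, rt
Reagents that add atoms: 2-(phenylsulfonyl)-3-phenyloxaziridine, O=S(=O)(c1ccccc1)N1OC1c1ccccc1
Why: Enolate hydroxylation with an N-sulfonyloxaziridine should deliver oxygen to the lactone enolate face anti to the bulky C12 substituent (trans product), and aqueous acetic acid then removes only the primary triethylsilyl ether.

Step 21
Reactants: 34 13,16-diol
Product: 35 13,16-diacetate (1-O-tert-butyldimethylsilyl ether)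
Conditions: Ac2O, pyridine, 4-(dimethylamino)pyridine (cat.), CH2Cl2, 0 °C to rt
Reagents that add atoms: acetic anhydride, CC(=O)OC(C)=O
Why: Acetylation installs both acetates of the target in one operation under conditions too mild to epimerise the trans α-acyloxy lactone.

Step 22
Reactants: 35 13,16-diacetate
Product: 36 C1 alcohol (13,16-diacetate)
Conditions: HF·pyridine, THF, 0 °C to rt
Reagents that add atoms: none
Why: Fluoride desilylation under mildly acidic conditions removes the remaining silyl ether without acyl migration or cleavage of the acetates and lactone.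

Step 23
Reactants: 36 C1 alcohol
Product: 37 C1 ketone (13,16-diacetate)
Conditions: DMP, NaHCO3, CH2Cl2, rt
Reagents that add atoms: none
Why: Buffered Dess–Martin oxidation gives the ketone without epimerising the adjacent ring-fusion carbon C10.

Step 24
Reactants: 37 C1 ketone
Product: 38 (3S,4R)-4-{(1R)-2-acetoxy-1-[(1R,3aR,8aS)-1,4,4-trimethyl-8-methylidenedecahydroazulen-1-yl]ethyl}-2-oxooxolan-3-yl acetate (CNP0234964.1)
Conditions: Zn, CH2Br2, TiCl4, THF–CH2Cl2, 0 °C to rt
Reagents that add atoms: dibromomethane, BrCBr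
Why: Takai–Lombardo methylenation is non-basic and selective for ketones over esters and lactones, so the hindered C1 ketone should be methylenated without epimerisation at C10 or C13 and without loss of the acetates.

**Compound list**

1 | 4,4-dimethylcyclohex-2-en-1-one | CC1(C)CCC(=O)C=C1 | starting material
2 | propa-1,2-diene (allene) | C=C=C | starting material
3 | (±)-cis-5,5-dimethyl-8-methylidenebicyclo[4.2.0]octan-2-one (racemic) | O=C1CCC(C)(C)[C@@H]2CC(=C)[C@H]12 | intermediate
4 | (±)-cis-6,6-dimethyl-9-methylidene-3-(trimethylsilyl)bicyclo[5.2.0]nonan-2-one | O=C1C([Si](C)(C)C)CCC(C)(C)[C@@H]2CC(=C)[C@H]12 | intermediate (not isolated)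
5 | (±)-cis-6,6-dimethyl-9-methylidenebicyclo[5.2.0]nonan-2-one (racemic) | O=C1CCCC(C)(C)[C@@H]2CC(=C)[C@H]12 | intermediate
6 | (±)-(1R*,2R*,7R*)-6,6-dimethyl-9-methylidenebicyclo[5.2.0]nonan-2-ol (racemic; OH cis to the cyclobutane) | O[C@@H]1CCCC(C)(C)[C@@H]2CC(=C)[C@H]12 | intermediate
7 | (1R,2R,7R)-6,6-dimethyl-9-methylidenebicyclo[5.2.0]nonan-2-yl acetate | CC(=O)O[C@@H]1CCCC(C)(C)[C@@H]2CC(=C)[C@H]12 | intermediate
8 | (1R,2R,7R)-6,6-dimethyl-9-methylidenebicyclo[5.2.0]nonan-2-ol | O[C@@H]1CCCC(C)(C)[C@@H]2CC(=C)[C@H]12 | intermediate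
9 | tert-butyl{[(1R,2R,7R)-6,6-dimethyl-9-methylidenebicyclo[5.2.0]nonan-2-yl]oxy}dimethylsilane | CC(C)(C)[Si](C)(C)O[C@@H]1CCCC(C)(C)[C@@H]2CC(=C)[C@H]12 | intermediate
10 | secondary ozonide of 9 (spiro-1,2,4-trioxolane at the former methylidene-bearing carbon) | CC(C)(C)[Si](C)(C)O[C@@H]1CCCC(C)(C)[C@@H]2CC3(OCOO3)[C@H]12 | intermediate (not isolated)
11 | (1S,2R,7R)-2-(tert-butyldimethylsilyloxy)-6,6-dimethylbicyclo[5.2.0]nonan-9-one | CC(C)(C)[Si](C)(C)O[C@@H]1CCCC(C)(C)[C@@H]2CC(=O)[C@H]12 | intermediate
12 | but-2-yn-1-ol | CC#CCO | starting material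
13 | triethyl(but-2-yn-1-yloxy)silane | CC#CCO[Si](CC)(CC)CC | intermediate
14 | chlorobis(cyclopentadienyl)[(E)-4-(triethylsilyloxy)but-2-en-2-yl]zirconium (Zr trans to the CH2O group) | C/C(=C\CO[Si](CC)(CC)CC)[Zr](Cl)(C1C=CC=C1)C1C=CC=C1 | intermediate (not isolated)
15 | triethyl[(E)-3-iodobut-2-en-1-yloxy]silane | I/C(C)=C/CO[Si](CC)(CC)CC | intermediate
16 | alkenyllithium from 15 (Li in place of iodine, geometry retained) | C/C([Li])=C\CO[Si](CC)(CC)CC | intermediate (not isolated)
17 | (1S,2R,7R,9S)-2-(tert-butyldimethylsilyloxy)-6,6-dimethyl-9-[(E)-4-(triethylsilyloxy)but-2-en-2-yl]bicyclo[5.2.0]nonan-9-ol | CC(C)(C)[Si](C)(C)O[C@@H]1CCCC(C)(C)[C@@H]2C[C@@](O)(/C(C)=C/CO[Si](CC)(CC)CC)[C@H]12 | intermediate (key-step precursor)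
18 | formaldehyde (from paraformaldehyde) | C=O | starting material
19 | chloro(methyl)aluminium alkoxide of 17 | CC(C)(C)[Si](C)(C)O[C@@H]1CCCC(C)(C)[C@@H]2C[C@@](O[Al](C)Cl)(/C(C)=C/CO[Si](CC)(CC)CC)[C@H]12 | intermediate (not isolated)
20 | (1S,3aR,8R,8aR)-8-(tert-butyldimethylsilyloxy)-1-[(2R)-1-hydroxy-3-(triethylsilyloxy)propan-2-yl]-1,4,4-trimethyloctahydroazulen-2(1H)-one (cis-fused; C9 methyl cis to C1) | CC(C)(C)[Si](C)(C)O[C@@H]1CCCC(C)(C)[C@@H]2CC(=O)[C@@](C)([C@H](CO)CO[Si](CC)(CC)CC)[C@H]12 | intermediate (key-step product)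
21 | 16-O-tert-butyldimethylsilyl ether of 20 | CC(C)(C)[Si](C)(C)O[C@@H]1CCCC(C)(C)[C@@H]2CC(=O)[C@@](C)([C@H](CO[Si](C)(C)C(C)(C)C)CO[Si](CC)(CC)CC)[C@H]12 | intermediate
22 | potassium C7=C8 enolate of 21 | CC(C)(C)[Si](C)(C)O[C@@H]1CCCC(C)(C)[C@@H]2C=C([O-])[C@@](C)([C@H](CO[Si](C)(C)C(C)(C)C)CO[Si](CC)(CC)CC)[C@H]12.[K+] | intermediate (not isolated)
23 | C7=C8 enol trifluoromethanesulfonate of 21 | CC(C)(C)[Si](C)(C)O[C@@H]1CCCC(C)(C)[C@@H]2C=C(OS(=O)(=O)C(F)(F)F)[C@@](C)([C@H](CO[Si](C)(C)C(C)(C)C)CO[Si](CC)(CC)CC)[C@H]12 | intermediate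
24 | 8-deoxo compound (C7, C8 = CH2; 1-O- and 16-O-tert-butyldimethylsilyl, 12-O-triethylsilyl) | CC(C)(C)[Si](C)(C)O[C@@H]1CCCC(C)(C)[C@@H]2CC[C@@](C)([C@H](CO[Si](C)(C)C(C)(C)C)CO[Si](CC)(CC)CC)[C@H]12 | intermediate
25 | C12 aldehyde (1-O- and 16-O-tert-butyldimethylsilyl) | CC(C)(C)[Si](C)(C)O[C@@H]1CCCC(C)(C)[C@@H]2CC[C@@](C)([C@H](CO[Si](C)(C)C(C)(C)C)C=O)[C@H]12 | intermediate
26 | methyl (Z)-enoate (C12=C13; C14 = CO2Me) | CC(C)(C)[Si](C)(C)O[C@@H]1CCCC(C)(C)[C@@H]2CC[C@@](C)([C@H](CO[Si](C)(C)C(C)(C)C)/C=C\C(=O)OC)[C@H]12 | intermediate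
27 | methyl (Z)-enoate with free 16-OH | CC(C)(C)[Si](C)(C)O[C@@H]1CCCC(C)(C)[C@@H]2CC[C@@](C)([C@H](CO)/C=C\C(=O)OC)[C@H]12 | intermediate (not isolated)
28 | 5-substituted 5,6-dihydro-2H-pyran-2-one (lactone O16–C14; C12=C13) | CC(C)(C)[Si](C)(C)O[C@@H]1CCCC(C)(C)[C@@H]2CC[C@@](C)([C@@H]3COC(=O)C=C3)[C@H]12 | intermediate
29 | trans-4-(hydroxymethyl)-5-substituted tetrahydropyran-2-one (C15 on C12) | CC(C)(C)[Si](C)(C)O[C@@H]1CCCC(C)(C)[C@@H]2CC[C@@](C)([C@@H]3COC(=O)C[C@H]3CO)[C@H]12 | intermediate (not isolated)
30 | γ-lactone alcohol (lactone O15–C14; free 16-OH; C11 and C12 as in the target) | CC(C)(C)[Si](C)(C)O[C@@H]1CCCC(C)(C)[C@@H]2CC[C@@](C)([C@H](CO)[C@@H]3COC(=O)C3)[C@H]12 | intermediate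
31 | 16-O-triethylsilyl ether of 30 | CC(C)(C)[Si](C)(C)O[C@@H]1CCCC(C)(C)[C@@H]2CC[C@@](C)([C@H](CO[Si](CC)(CC)CC)[C@@H]3COC(=O)C3)[C@H]12 | intermediate
32 | potassium lactone enolate of 31 | CC(C)(C)[Si](C)(C)O[C@@H]1CCCC(C)(C)[C@@H]2CC[C@@](C)([C@H](CO[Si](CC)(CC)CC)[C@@H]3COC([O-])=C3)[C@H]12.[K+] | intermediate (not isolated)
33 | (13S)-13-hydroxy lactone, 16-O-triethylsilyl ether | CC(C)(C)[Si](C)(C)O[C@@H]1CCCC(C)(C)[C@@H]2CC[C@@](C)([C@H](CO[Si](CC)(CC)CC)[C@@H]3COC(=O)[C@H]3O)[C@H]12 | intermediate (not isolated)
34 | 13,16-diol (1-O-tert-butyldimethylsilyl) | CC(C)(C)[Si](C)(C)O[C@@H]1CCCC(C)(C)[C@@H]2CC[C@@](C)([C@H](CO)[C@@H]3COC(=O)[C@H]3O)[C@H]12 | intermediate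
35 | 13,16-diacetate (1-O-tert-butyldimethylsilyl) | CC(C)(C)[Si](C)(C)O[C@@H]1CCCC(C)(C)[C@@H]2CC[C@@](C)([C@H](COC(C)=O)[C@@H]3COC(=O)[C@H]3OC(C)=O)[C@H]12 | intermediate
36 | C1 alcohol, 13,16-diacetate | O[C@@H]1CCCC(C)(C)[C@@H]2CC[C@@](C)([C@H](COC(C)=O)[C@@H]3COC(=O)[C@H]3OC(C)=O)[C@H]12 | intermediate
37 | C1 ketone, 13,16-diacetate | O=C1CCCC(C)(C)[C@@H]2CC[C@@](C)([C@H](COC(C)=O)[C@@H]3COC(=O)[C@H]3OC(C)=O)[C@H]12 | intermediate
38 | (3S,4R)-4-{(1R)-2-acetoxy-1-[(1R,3aR,8aS)-1,4,4-trimethyl-8-methylidenedecahydroazulen-1-yl]ethyl}-2-oxooxolan-3-yl acetate | C=C1CCCC(C)(C)[C@@H]2CC[C@@](C)([C@H](COC(C)=O)[C@@H]3COC(=O)[C@H]3OC(C)=O)[C@H]12 | target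

**Step count and risks**

Total: 24 steps. Longest linear sequence: 22 steps (steps 1–7, then 10–24; steps 8–9 make the side-chain iodide).

Steps most likely to fail:

1. Step 11 (key step). Proton loss from the C9 cation or chloride capture may outrun the C10 shift. The aluminium alkoxide may deliver the aldehyde from its own side and so select the other C8–C9 rotamer, giving the C9/C11-epimeric pair. The Lewis acid may also ionise the allylic silyl ether. The fallback changes the electrophile class and the terminating group; it sets out from 17 and returns at 20. Silylation of 17 with 1-(trimethylsilyl)imidazole gives the C8 trimethylsilyl ether F1, which cannot bind or deliver the electrophile. Benzyl chloromethyl ether with SnCl4 and 2,6-di-tert-butylpyridine in CH2Cl2 at −78 °C supplies a free benzyloxymethyl cation; its addition to C11 is terminated by the same C10 shift with loss of the silyl group, giving the C16 benzyl ether F2. Hydrogenolysis (H2, Pd(OH)2 on carbon, EtOAc) then gives 20.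

2. Step 2. The cyclobutyl methine may migrate in place of the methylene carbon, which would put the new CH2 between C1 and C10; double homologation and Lewis-acid-induced acyl shift of the β,γ-unsaturated ketone would drain material further. The fallback replaces diazoalkane insertion by a Saegusa–Ito ring expansion whose regiochemistry is fixed by enolisation; it sets out from 3 and returns at 5. LiN(i-Pr)2 and Me3SiCl at −78 °C give the kinetic silyl enol ether F3 on the CH2 side. Et2Zn/CH2I2 cyclopropanates this more electron-rich alkene to the siloxycyclopropane F4. FeCl3 in DMF opens it to the ring-enlarged β-chloro ketone F5, and NaOAc in MeOH eliminates to the cycloheptenone F6. Conjugate reduction with [CuH(PPh3)]6 gives 5.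

3. Step 18. Triplet benzophenone may abstract hydrogen from the substrate (C–H next to the silyloxy oxygen) and not from methanol. The hindered C12 may trap the hydroxymethyl radical too slowly, so that photodimerisation or simple reduction of the lactone competes, and the acyl shift may stop short. The fallback uses a polar conjugate addition in place of the radical one; it sets out from 28 and returns at 30. (i-PrO)Me2SiCH2MgCl with catalytic CuBr·SMe2 and Me3SiCl in THF at −78 °C should add trans to the C11 substituent to give the silylmethyl lactone F7. Tamao–Fleming oxidation (H2O2, KF, KHCO3, THF–MeOH) unmasks the hydroxymethyl group (compound 29), and catalytic camphorsulfonic acid completes the acyl shift to 30.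

Further compounds
F1 | step 11 | C8 trimethylsilyl ether of 17 | CC(C)(C)[Si](C)(C)O[C@@H]1CCCC(C)(C)[C@@H]2C[C@@](O[Si](C)(C)C)(/C(C)=C/CO[Si](CC)(CC)CC)[C@H]12
F2 | step 11 | C16 benzyl ether of 20 | CC(C)(C)[Si](C)(C)O[C@@H]1CCCC(C)(C)[C@@H]2CC(=O)[C@@](C)([C@H](COCc3ccccc3)CO[Si](CC)(CC)CC)[C@H]12
F3 | step 2 | (±)-cis-5,5-dimethyl-8-methylidene-2-(trimethylsilyloxy)bicyclo[4.2.0]oct-2-ene | C[Si](C)(C)OC1=CCC(C)(C)[C@@H]2CC(=C)[C@H]12
F4 | step 2 | siloxycyclopropane from F3 (CH2 added across the enol ether double bond) | C[Si](C)(C)OC12CC1CC(C)(C)[C@@H]3CC(=C)[C@H]23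
F5 | step 2 | (±)-cis-4-chloro-6,6-dimethyl-9-methylidenebicyclo[5.2.0]nonan-2-one | O=C1CC(Cl)CC(C)(C)[C@@H]2CC(=C)[C@H]12
F6 | step 2 | (±)-cis-6,6-dimethyl-9-methylidenebicyclo[5.2.0]non-3-en-2-one | O=C1C=CCC(C)(C)[C@@H]2CC(=C)[C@H]12
F7 | step 18 | trans-4-[(isopropoxydimethylsilyl)methyl]-5-substituted tetrahydropyran-2-one | CC(C)(C)[Si](C)(C)O[C@@H]1CCCC(C)(C)[C@@H]2CC[C@@](C)([C@@H]3COC(=O)C[C@H]3C[Si](C)(C)OC(C)C)[C@H]12
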